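**Retrosynthetic overview** (C1 = carbinol carbon, C17 = end of the chain)
1. The end game frees the C14 ketone from a 1,3-dithiane and places the acetate on C1-OH. Both groups stay masked (OTBS, dithiane) while the chain is assembled.
2. The C5–C6 bond comes from an allylic bromide (furan + C1–C5) and a lithiated allylic phenyl sulfone (C6–C17), followed by Pd-catalysed hydride removal of the sulfonyl group.
3. The C1–C2 bond is the key bond and sets the only stereocentre, by asymmetric allylboration of furan-3-carbaldehyde. C3=C4 follows from alkene cleavage and an E-selective stabilised Wittig reaction.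
4. For C13–C14, geraniol (which brings the other two E-alkenes) is oxidised at its E-methyl group, brominated, and alkylated with the lithiated dithiane of isovaleraldehyde.
5. No ring of the target is built, because the furan is bought with the aldehyde. The only ring made is the temporary dithiane, which is opened in the last step.

Assumption: the centre written [C@@H] reads as (S) (O > 3-furyl > CH2 > H), all three alkenes are E, and bench reagents ((−)-Ipc2BOMe, allylMgBr, the stabilised ylide, PhSO2Na) are bought.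

**West fragment**

Step 1
Reactants: 1 furan-3-carbaldehyde
Product: 3 (1S)-1-(furan-3-yl)but-3-en-1-ol, via borinate ester 2 (not isolated)
Conditions: (−)-Ipc2BOMe (1.3 equiv), allylMgBr (1.25 equiv), Et2O, 0 °C to rt, Mg salts filtered off; 1, Et2O–pentane, −100 °C, 1 h; then 3 M NaOH, 30% H2O2, 0 °C to rt
Reagents that add atoms: allylmagnesium bromide, C=CC[Mg]Br
Why: In this Brown asymmetric carbonyl allylation, the allylborane carrying (+)-α-pinene-derived isopinocampheyl groups delivers allyl to the Si face of the aldehyde through a chair Zimmerman–Traxler transition state, which forms C1–C2 and sets C1 as (S) (the sense in which benzaldehyde gives the (S)-carbinol), and salt-free reagent at −100 °C gives heteroaryl carbinols in very high ee.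

Step 2
Reactants: 3 (1S)-1-(furan-3-yl)but-3-en-1-ol
Product: 4 tert-butyl{[(1S)-1-(furan-3-yl)but-3-en-1-yl]oxy}dimethylsilane
Conditions: TBSCl, imidazole, DMF, rt
Reagents that add atoms: tert-butyldimethylsilyl chloride, CC(C)(C)[Si](C)(C)Cl
Why: Imidazole-promoted silyl ether protection of the secondary alcohol leaves the stereocentre untouched and gives a group that withstands the oxidants, hydrides and organolithiums ahead.

Step 3
Reactants: 4 tert-butyl{[(1S)-1-(furan-3-yl)but-3-en-1-yl]oxy}dimethylsilane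
Product: 6 (3S)-3-[(tert-butyldimethylsilyl)oxy]-3-(furan-3-yl)propanal, via vicinal diol 5 (not isolated)
Conditions: OsO4 (2 mol %), NaIO4 (4 equiv), 2,6-lutidine (2 equiv), dioxane–H2O 3:1, rt
Reagents that add atoms: sodium periodate, [Na+].[O-]I(=O)(=O)=O; water, O
Why: In this Lemieux–Johnson oxidative cleavage, OsO4 dihydroxylates the only non-aromatic alkene far faster than it attacks the furan, NaIO4 cleaves the diol at once, and 2,6-lutidine keeps the medium neutral so the β-silyloxy aldehyde does not eliminate.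

Step 4
Reactants: 6 (3S)-3-[(tert-butyldimethylsilyl)oxy]-3-(furan-3-yl)propanal
Product: 7 ethyl (2E,5S)-5-[(tert-butyldimethylsilyl)oxy]-5-(furan-3-yl)-2-methylpent-2-enoate
Conditions: Ph3P=C(CH3)CO2Et (1.5 equiv), CH2Cl2, rt to 40 °C
Reagents that add atoms: ethyl 2-(triphenylphosphoranylidene)propanoate, CCOC(=O)C(C)=P(c1ccccc1)(c1ccccc1)c1ccccc1
Why: A Wittig olefination with a stabilised α-methyl ylide gives the E-trisubstituted enoate (typically at least 95:5) under neutral conditions that spare the β-silyloxy group and the furan.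

Step 5
Reactants: 7 ethyl (2E,5S)-5-[(tert-butyldimethylsilyl)oxy]-5-(furan-3-yl)-2-methylpent-2-enoate
Product: 8 (2E,5S)-5-[(tert-butyldimethylsilyl)oxy]-5-(furan-3-yl)-2-methylpent-2-en-1-ol
Conditions: i-Bu2AlH (2.5 equiv), CH2Cl2, −78 °C; aq. potassium sodium tartrate
Reagents that add atoms: none
Why: Hydride 1,2-reduction of an enoate with i-Bu2AlH gives the allylic alcohol cleanly without conjugate reduction or change of alkene geometry.

Step 6
Reactants: 8 (2E,5S)-5-[(tert-butyldimethylsilyl)oxy]-5-(furan-3-yl)-2-methylpent-2-en-1-ol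
Product: 9 {[(1S,3E)-5-bromo-1-(furan-3-yl)-4-methylpent-3-en-1-yl]oxy}(tert-butyl)dimethylsilane
Conditions: CBr4, PPh3, CH2Cl2, −20 to 0 °C
Reagents that add atoms: carbon tetrabromide, BrC(Br)(Br)Br
Why: The Appel reaction converts the primary allylic alcohol to the bromide by SN2 under essentially neutral conditions, so the alkene geometry, the silyl ether and the furan are kept.

**East fragment**

Step 7
Reactants: 10 geraniol, (2E)-3,7-dimethylocta-2,6-dien-1-ol
Product: 11 tert-butyl{[(2E)-3,7-dimethylocta-2,6-dien-1-yl]oxy}dimethylsilane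
Conditions: TBSCl, imidazole, DMF, rt
Reagents that add atoms: tert-butyldimethylsilyl chloride, CC(C)(C)[Si](C)(C)Cl
Why: Silyl ether protection of the primary allylic alcohol is near quantitative and, unlike an ester, survives the dithiane anion used later.

Step 8
Reactants: 11 tert-butyl{[(2E)-3,7-dimethylocta-2,6-dien-1-yl]oxy}dimethylsilane
Product: 12 (2E,6E)-8-[(tert-butyldimethylsilyl)oxy]-2,6-dimethylocta-2,6-dien-1-ol
Conditions: SeO2 (0.2 equiv), t-BuOOH (2.5 equiv, decane), salicylic acid (0.1 equiv), CH2Cl2, 0 °C to rt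
Reagents that add atoms: tert-butyl hydroperoxide, CC(C)(C)OO
Why: Catalytic SeO2 allylic oxidation (ene reaction, then [2,3]-sigmatropic shift) picks the more electron-rich distal alkene and oxidises only its E-methyl group, which fixes the C11=C12 geometry.

Step 9
Reactants: 12 (2E,6E)-8-[(tert-butyldimethylsilyl)oxy]-2,6-dimethylocta-2,6-dien-1-ol
Product: 13 {[(2E,6E)-8-bromo-3,7-dimethylocta-2,6-dien-1-yl]oxy}(tert-butyl)dimethylsilane
Conditions: CBr4, PPh3, CH2Cl2, −20 to 0 °C
Reagents that add atoms: carbon tetrabromide, BrC(Br)(Br)Br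
Why: The Appel reaction gives the primary allylic bromide by SN2 with retention of both E-alkenes and of the silyl ether.

Step 10
Reactants: 14 isovaleraldehyde (3-methylbutanal); 15 propane-1,3-dithiol
Product: 16 2-(2-methylpropyl)-1,3-dithiane
Conditions: BF3·OEt2 (0.2 equiv), CH2Cl2, 0 °C to rt
Reagents that add atoms: none
Why: Lewis-acid-catalysed thioacetalisation of an unhindered aldehyde is fast and high-yielding and provides the acyl-anion equivalent for C14.

Step 11
Reactants: 16 2-(2-methylpropyl)-1,3-dithiane; 13 {[(2E,6E)-8-bromo-3,7-dimethylocta-2,6-dien-1-yl]oxy}(tert-butyl)dimethylsilane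
Product: 18 tert-butyl({(2E,6E)-3,7-dimethyl-8-[2-(2-methylpropyl)-1,3-dithian-2-yl]octa-2,6-dien-1-yl}oxy)dimethylsilane, via 2-lithiodithiane 17 (not isolated)
Conditions: 16 (1.2 equiv), n-BuLi, THF, −30 °C, 2 h; then 13, −78 to −20 °C
Reagents that add atoms: none
Why: In this Corey–Seebach umpolung alkylation the soft dithiane anion displaces the unhindered primary allylic bromide by direct SN2, which makes C13–C14 without moving or isomerising the alkene.

Step 12
Reactants: 18 tert-butyl({(2E,6E)-3,7-dimethyl-8-[2-(2-methylpropyl)-1,3-dithian-2-yl]octa-2,6-dien-1-yl}oxy)dimethylsilane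
Product: 19 (2E,6E)-3,7-dimethyl-8-[2-(2-methylpropyl)-1,3-dithian-2-yl]octa-2,6-dien-1-ol
Conditions: TBAF, THF, 0 °C to rt
Reagents that add atoms: none
Why: Fluoride-driven desilylation removes the primary TBS ether and nothing else in the molecule reacts with fluoride.

Step 13
Reactants: 19 (2E,6E)-3,7-dimethyl-8-[2-(2-methylpropyl)-1,3-dithian-2-yl]octa-2,6-dien-1-ol
Product: 20 2-[(2E,6E)-8-bromo-2,6-dimethylocta-2,6-dien-1-yl]-2-(2-methylpropyl)-1,3-dithiane
Conditions: CBr4, PPh3, CH2Cl2, −20 to 0 °C; used at once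
Reagents that add atoms: carbon tetrabromide, BrC(Br)(Br)Br
Why: The Appel reaction turns the geraniol-type alcohol into the E-allylic bromide under neutral conditions that the thioacetal tolerates.

Step 14
Reactants: 20 2-[(2E,6E)-8-bromo-2,6-dimethylocta-2,6-dien-1-yl]-2-(2-methylpropyl)-1,3-dithiane
Product: 21 2-[(2E,6E)-8-(benzenesulfonyl)-2,6-dimethylocta-2,6-dien-1-yl]-2-(2-methylpropyl)-1,3-dithiane
Conditions: PhSO2Na (1.5 equiv), DMF, 0 °C to rt
Reagents that add atoms: sodium benzenesulfinate, [Na+].[O-]S(=O)c1ccccc1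
Why: SN2 S-alkylation of the sulfinate by a primary allylic bromide gives the allylic sulfone with the E-alkene retained.

**Union and end game**

Step 15
Reactants: 21 2-[(2E,6E)-8-(benzenesulfonyl)-2,6-dimethylocta-2,6-dien-1-yl]-2-(2-methylpropyl)-1,3-dithiane; 9 {[(1S,3E)-5-bromo-1-(furan-3-yl)-4-methylpent-3-en-1-yl]oxy}(tert-butyl)dimethylsilane
Product: 23 tert-butyl({(1S,3E,7E,11E)-6-(benzenesulfonyl)-1-(furan-3-yl)-4,8,12-trimethyl-13-[2-(2-methylpropyl)-1,3-dithian-2-yl]trideca-3,7,11-trien-1-yl}oxy)dimethylsilane (both C6 epimers), via lithiated sulfone 22 (not isolated)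
Conditions: 21, n-BuLi (1.05 equiv), THF–DMPU, −78 °C; then 9, −78 to −40 °C
Reagents that add atoms: none
Why: In this Biellmann-type sulfone alkylation the allylic sulfonyl carbanion reacts at its α-carbon with the allylic bromide by SN2, which forms C5–C6 with all alkenes unchanged, and the new C6 centre does not matter because it is erased in the next step.

Step 16
Reactants: 23 coupled sulfone (name as in step 15)
Product: 24 tert-butyl({(1S,3E,7E,11E)-1-(furan-3-yl)-4,8,12-trimethyl-13-[2-(2-methylpropyl)-1,3-dithian-2-yl]trideca-3,7,11-trien-1-yl}oxy)dimethylsilane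
Conditions: PdCl2(dppp) (10 mol %), LiEt3BH (3 equiv), THF, 0 °C
Reagents that add atoms: none
Why: In this Pd-catalysed reductive desulfonylation (allylic hydride substitution), zerovalent palladium formed in situ ionises the allylic sulfone to a π-allyl complex and hydride goes to the less substituted terminus C6, so C7=C8 stays in place and E while the silyl ether, furan and dithiane are inert to the hydride.

Step 17
Reactants: 24 silyl ether (name as in step 16)
Product: 25 (1S,3E,7E,11E)-1-(furan-3-yl)-4,8,12-trimethyl-13-[2-(2-methylpropyl)-1,3-dithian-2-yl]trideca-3,7,11-trien-1-ol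
Conditions: TBAF, THF, 0 °C to rt
Reagents that add atoms: none
Why: Fluoride-driven desilylation breaks only the Si–O bond, so C1 keeps its (S) configuration, and the base-sensitive β,γ-enone is still masked at this point.

Step 18
Reactants: 25 (1S,3E,7E,11E)-1-(furan-3-yl)-4,8,12-trimethyl-13-[2-(2-methylpropyl)-1,3-dithian-2-yl]trideca-3,7,11-trien-1-ol
Product: 26 (1S,3E,7E,11E)-1-(furan-3-yl)-4,8,12-trimethyl-13-[2-(2-methylpropyl)-1,3-dithian-2-yl]trideca-3,7,11-trien-1-yl acetate
Conditions: Ac2O, pyridine, DMAP (cat.), CH2Cl2, 0 °C to rt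
Reagents that add atoms: acetic anhydride, CC(=O)OC(C)=O
Why: DMAP-catalysed O-acylation takes place at oxygen only and therefore retains the configuration at C1.

Step 19
Reactants: 26 acetate (name as in step 18)
Product: 27 (1S,3E,7E,11E)-1-(furan-3-yl)-4,8,12,16-tetramethyl-14-oxoheptadeca-3,7,11-trien-1-yl acetate (target)
Conditions: MeI (15 equiv), CaCO3 (8 equiv), MeCN–H2O 9:1, 35–40 °C, dark
Reagents that add atoms: water, O
Why: Alkylative thioacetal hydrolysis (S-methylation, then attack of water) needs neither oxidant nor heavy metal and is buffered to neutrality by CaCO3, so the furan, the acetate and the non-conjugated position of C11=C12 are preserved.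

**Compound list**
1 | furan-3-carbaldehyde | O=Cc1ccoc1 | starting material
2 | (1S)-1-(furan-3-yl)but-3-en-1-yl diisopinocampheylborinate | B(O[C@@H](CC=C)c1ccoc1)([C@@H]1C[C@@H]2C[C@H]([C@H]1C)C2(C)C)[C@@H]1C[C@@H]2C[C@H]([C@H]1C)C2(C)C | intermediate
3 | (1S)-1-(furan-3-yl)but-3-en-1-ol | O[C@@H](CC=C)c1ccoc1 | intermediate
4 | tert-butyl{[(1S)-1-(furan-3-yl)but-3-en-1-yl]oxy}dimethylsilane | CC(C)(C)[Si](C)(C)O[C@@H](CC=C)c1ccoc1 | intermediate
5 | (4S)-4-[(tert-butyldimethylsilyl)oxy]-4-(furan-3-yl)butane-1,2-diol (C2 epimers) | CC(C)(C)[Si](C)(C)O[C@@H](CC(O)CO)c1ccoc1 | intermediate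
6 | (3S)-3-[(tert-butyldimethylsilyl)oxy]-3-(furan-3-yl)propanal | CC(C)(C)[Si](C)(C)O[C@@H](CC=O)c1ccoc1 | intermediate
7 | ethyl (2E,5S)-5-[(tert-butyldimethylsilyl)oxy]-5-(furan-3-yl)-2-methylpent-2-enoate | CC(C)(C)[Si](C)(C)O[C@@H](C/C=C(\C)C(=O)OCC)c1ccoc1 | intermediate
8 | (2E,5S)-5-[(tert-butyldimethylsilyl)oxy]-5-(furan-3-yl)-2-methylpent-2-en-1-ol | CC(C)(C)[Si](C)(C)O[C@@H](C/C=C(\C)CO)c1ccoc1 | intermediate
9 | {[(1S,3E)-5-bromo-1-(furan-3-yl)-4-methylpent-3-en-1-yl]oxy}(tert-butyl)dimethylsilane | CC(C)(C)[Si](C)(C)O[C@@H](C/C=C(\C)CBr)c1ccoc1 | intermediate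
10 | geraniol | OC/C=C(\C)CCC=C(C)C | starting material
11 | tert-butyl{[(2E)-3,7-dimethylocta-2,6-dien-1-yl]oxy}dimethylsilane | CC(C)(C)[Si](C)(C)OC/C=C(\C)CCC=C(C)C | intermediate
12 | (2E,6E)-8-[(tert-butyldimethylsilyl)oxy]-2,6-dimethylocta-2,6-dien-1-ol | CC(C)(C)[Si](C)(C)OC/C=C(\C)CC/C=C(\C)CO | intermediate
13 | {[(2E,6E)-8-bromo-3,7-dimethylocta-2,6-dien-1-yl]oxy}(tert-butyl)dimethylsilane | CC(C)(C)[Si](C)(C)OC/C=C(\C)CC/C=C(\C)CBr | intermediate
14 | isovaleraldehyde | CC(C)CC=O | starting material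
15 | propane-1,3-dithiol | SCCCS | starting material
16 | 2-(2-methylpropyl)-1,3-dithiane | CC(C)CC1SCCCS1 | intermediate
17 | 2-lithio-2-(2-methylpropyl)-1,3-dithiane | [Li]C1(CC(C)C)SCCCS1 | intermediate
18 | tert-butyl({(2E,6E)-3,7-dimethyl-8-[2-(2-methylpropyl)-1,3-dithian-2-yl]octa-2,6-dien-1-yl}oxy)dimethylsilane | CC(C)(C)[Si](C)(C)OC/C=C(\C)CC/C=C(\C)CC1(CC(C)C)SCCCS1 | intermediate
19 | (2E,6E)-3,7-dimethyl-8-[2-(2-methylpropyl)-1,3-dithian-2-yl]octa-2,6-dien-1-ol | OC/C=C(\C)CC/C=C(\C)CC1(CC(C)C)SCCCS1 | intermediate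
20 | 2-[(2E,6E)-8-bromo-2,6-dimethylocta-2,6-dien-1-yl]-2-(2-methylpropyl)-1,3-dithiane | BrC/C=C(\C)CC/C=C(\C)CC1(CC(C)C)SCCCS1 | intermediate
21 | 2-[(2E,6E)-8-(benzenesulfonyl)-2,6-dimethylocta-2,6-dien-1-yl]-2-(2-methylpropyl)-1,3-dithiane | O=S(=O)(C/C=C(\C)CC/C=C(\C)CC1(CC(C)C)SCCCS1)c1ccccc1 | intermediate
22 | α-lithio derivative of sulfone 21 | [Li]C(/C=C(\C)CC/C=C(\C)CC1(CC(C)C)SCCCS1)S(=O)(=O)c1ccccc1 | intermediate
23 | tert-butyl({(1S,3E,7E,11E)-6-(benzenesulfonyl)-1-(furan-3-yl)-4,8,12-trimethyl-13-[2-(2-methylpropyl)-1,3-dithian-2-yl]trideca-3,7,11-trien-1-yl}oxy)dimethylsilane (C6 epimers) | CC(C)(C)[Si](C)(C)O[C@@H](C/C=C(\C)CC(/C=C(\C)CC/C=C(\C)CC1(CC(C)C)SCCCS1)S(=O)(=O)c1ccccc1)c1ccoc1 | intermediate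
24 | tert-butyl({(1S,3E,7E,11E)-1-(furan-3-yl)-4,8,12-trimethyl-13-[2-(2-methylpropyl)-1,3-dithian-2-yl]trideca-3,7,11-trien-1-yl}oxy)dimethylsilane | CC(C)(C)[Si](C)(C)O[C@@H](C/C=C(\C)CC/C=C(\C)CC/C=C(\C)CC1(CC(C)C)SCCCS1)c1ccoc1 | intermediate
25 | (1S,3E,7E,11E)-1-(furan-3-yl)-4,8,12-trimethyl-13-[2-(2-methylpropyl)-1,3-dithian-2-yl]trideca-3,7,11-trien-1-ol | O[C@@H](C/C=C(\C)CC/C=C(\C)CC/C=C(\C)CC1(CC(C)C)SCCCS1)c1ccoc1 | intermediate
26 | (1S,3E,7E,11E)-1-(furan-3-yl)-4,8,12-trimethyl-13-[2-(2-methylpropyl)-1,3-dithian-2-yl]trideca-3,7,11-trien-1-yl acetate | CC(=O)O[C@@H](C/C=C(\C)CC/C=C(\C)CC/C=C(\C)CC1(CC(C)C)SCCCS1)c1ccoc1 | intermediate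
27 | (1S,3E,7E,11E)-1-(furan-3-yl)-4,8,12,16-tetramethyl-14-oxoheptadeca-3,7,11-trien-1-yl acetate | CC(=O)O[C@@H](C/C=C(\C)CC/C=C(\C)CC/C=C(\C)CC(=O)CC(C)C)c1ccoc1 | target

**Totals**
Total step count: 19.
Longest linear sequence: 12 steps, from geraniol 10 through steps 7–9 and 11–19. The west branch from 1 takes 11 steps.

**Three steps most likely to fail**

Step 3. The risks are over-oxidation next to the furan and β-elimination of aldehyde 6. The fallback drops the aldehyde and builds C3=C4 by olefin cross-metathesis. It sets out from 4 and comes back at 8, replacing steps 3–5. Alkene 4 and methacrolein (5 equiv) with the second-generation Hoveyda–Grubbs catalyst (5 mol %) in CH2Cl2 at 40 °C give (2E,5S)-5-[(tert-butyldimethylsilyl)oxy]-5-(furan-3-yl)-2-methylpent-2-enal F1, the E isomer being strongly favoured. Luche reduction (NaBH4, CeCl3·7H2O, MeOH, 0 °C) then gives 8.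

Step 16. The risks are that the thioacetal binds the palladium catalyst, or that the alkene is partly transposed. The fallback keeps divalent sulfur out of the palladium step by joining the chain first and bringing in the dithiane afterwards. It sets out from 10 and 9 and comes back at 24.
- Geraniol 10 with PBr3 (Et2O, 0 °C) gives geranyl bromide F2.
- PhSO2Na in DMF gives geranyl phenyl sulfone F3.
- SeO2 (cat.)/t-BuOOH gives (2E,6E)-8-(benzenesulfonyl)-2,6-dimethylocta-2,6-dien-1-ol F4.
- Two equivalents of n-BuLi (THF–DMPU, −78 °C) give the C,O-dilithio derivative F5. Its carbanion is alkylated by 9 to the coupled hydroxy sulfone F6.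
- PdCl2(dppp)/LiEt3BH, now acting on a substrate without a thioacetal, gives the trienol F7.
- CBr4/PPh3 gives the trienyl bromide F8, which is alkylated by 17 (made from 16 as in step 11) to give 24.

Step 19. The risks are slow hydrolysis of the hindered dithiane, solvolysis of the furyl-carbinyl acetate on long warming, and drift of the β,γ-enone into conjugation. The fallback unmasks the ketone while C1 still carries the robust silyl ether and ends the synthesis on an acylation under non-basic conditions. It sets out from 24 and comes back at 27.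
- MeI/CaCO3 in aqueous MeCN on 24 gives the keto silyl ether F9.
- HF·pyridine buffered with pyridine (THF, 0 °C to rt) gives the hydroxy ketone F10 without exposing the enone to basic fluoride.
- Ac2O/pyridine (CH2Cl2, 0 °C) gives 27.

**Further compounds**
F1 | step 3 | (2E,5S)-5-[(tert-butyldimethylsilyl)oxy]-5-(furan-3-yl)-2-methylpent-2-enal | CC(C)(C)[Si](C)(C)O[C@@H](C/C=C(\C)C=O)c1ccoc1
F2 | step 16 | geranyl bromide | BrC/C=C(\C)CCC=C(C)C
F3 | step 16 | geranyl phenyl sulfone | O=S(=O)(C/C=C(\C)CCC=C(C)C)c1ccccc1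
F4 | step 16 | (2E,6E)-8-(benzenesulfonyl)-2,6-dimethylocta-2,6-dien-1-ol | O=S(=O)(C/C=C(\C)CC/C=C(\C)CO)c1ccccc1
F5 | step 16 | C,O-dilithio derivative of F4 | [Li]C(/C=C(\C)CC/C=C(\C)CO[Li])S(=O)(=O)c1ccccc1
F6 | step 16 | coupled hydroxy sulfone, (2E,6E,10E,13S)-8-(benzenesulfonyl)-13-[(tert-butyldimethylsilyl)oxy]-13-(furan-3-yl)-2,6,10-trimethyltrideca-2,6,10-trien-1-ol (C8 epimers) | CC(C)(C)[Si](C)(C)O[C@@H](C/C=C(\C)CC(/C=C(\C)CC/C=C(\C)CO)S(=O)(=O)c1ccccc1)c1ccoc1
F7 | step 16 | trienol, (2E,6E,10E,13S)-13-[(tert-butyldimethylsilyl)oxy]-13-(furan-3-yl)-2,6,10-trimethyltrideca-2,6,10-trien-1-ol | CC(C)(C)[Si](C)(C)O[C@@H](C/C=C(\C)CC/C=C(\C)CC/C=C(\C)CO)c1ccoc1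
F8 | step 16 | trienyl bromide, {[(1S,3E,7E,11E)-13-bromo-1-(furan-3-yl)-4,8,12-trimethyltrideca-3,7,11-trien-1-yl]oxy}(tert-butyl)dimethylsilane | CC(C)(C)[Si](C)(C)O[C@@H](C/C=C(\C)CC/C=C(\C)CC/C=C(\C)CBr)c1ccoc1
F9 | step 19 | keto silyl ether, (6E,10E,14E,17S)-17-[(tert-butyldimethylsilyl)oxy]-17-(furan-3-yl)-2,6,10,14-tetramethylheptadeca-6,10,14-trien-4-one | CC(C)(C)[Si](C)(C)O[C@@H](C/C=C(\C)CC/C=C(\C)CC/C=C(\C)CC(=O)CC(C)C)c1ccoc1
F10 | step 19 | hydroxy ketone, (6E,10E,14E,17S)-17-(furan-3-yl)-17-hydroxy-2,6,10,14-tetramethylheptadeca-6,10,14-trien-4-one | O[C@@H](C/C=C(\C)CC/C=C(\C)CC/C=C(\C)CC(=O)CC(C)C)c1ccoc1
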